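**Plan**

- Retrosynthesis (target numbered as a 4H-inden-4-one; ring A = cyclohexenone, ring B = cyclopentane): the C6–CH2 bond to the side chain is cut together with a 1,3-transposition of the enone (C4=O/C5=C6 from C6=O/C4=C5). Then C4–C5 and C3a–C7a are cut in one step, and last the trisubstituted C=C of the open chain and the allyl–metal terminus of the aryl side chain.
- Enabling feature: once C6 carries the carbonyl, C4–C3a–C7a–C7–C6 of ring A is a 1,5-dicarbonyl array. The quaternary carbons C3a (α to C4) and C7a (β to C6) are neighbours already bridged by C1–C3 of ring B, and C5 is α′ to C6. An open keto aldehyde can therefore close by Michael addition (C3a–C7a) and aldol condensation (C4–C5).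
- Forward: cross-metathesis builds the open-chain enone aldehyde; the cascade closes ring B, then ring A; an allylbarium reagent adds the aryl side chain to the ring-A ketone; oxidative transposition and desilylation finish.
- Stereochemistry: both quaternary centres arise in the Michael event, the absolute sense from a chiral primary amine (enamine face) and the cis relation from the ring closure. The racemic centre of the chain is erased, and the (E)-olefin comes from Riley oxidation of a prenyl group and is kept in the allylbarium addition.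

Key step: step 6

Assumption: which pseudoenantiomeric cinchona amine gives the (3aR,7aS) series in step 6 cannot be told in advance; the quinine-derived amine is written, and its quinidine-derived counterpart would be used if the sense of induction is the opposite.

**Route**

Step 1
Reactants: 1 4-bromo-2-methylbut-1-ene; 2 methacrolein (2-methylprop-2-enal)
Product: 5 2,6-dimethylhept-6-enal (racemic), via Grignard reagent 3 (not isolated), via silyl enol ether 4 (not isolated)
Conditions: Mg, THF; then CuBr·SMe2 (5 mol %), Me3SiCl, HMPA, 2, THF, −78 °C; then 1 M HCl, rt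
Reagents that add atoms: none
Why: Copper-catalysed, Me3SiCl-accelerated conjugate addition of the homoallyl Grignard reagent 3 to the enal should give silyl enol ether 4, whose hydrolysis frees the α-methyl aldehyde; the new stereocentre may stay racemic because it is erased in step 6.

Step 2
Reactants: 6 5,5-dimethyldihydrofuran-2(3H)-one
Product: 7 4-hydroxy-N-methoxy-N,4-dimethylpentanamide
Conditions: MeNH(OMe)·HCl, i-PrMgCl, THF, −20 °C to 0 °C; aq. NH4Cl
Reagents that add atoms: N,O-dimethylhydroxylamine hydrochloride, CNOC.Cl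
Why: Aminolysis of the lactone by the chloromagnesium amide made in the flask (Weinreb amide formation) should open the ring to the hydroxy amide without over-addition.

Step 3
Reactants: 7 4-hydroxy-N-methoxy-N,4-dimethylpentanamide
Product: 8 N-methoxy-N,4-dimethyl-4-[(triethylsilyl)oxy]pentanamide
Conditions: Et3SiOTf, 2,6-lutidine, CH2Cl2, 0 °C
Reagents that add atoms: triethylsilyl trifluoromethanesulfonate, CC[Si](CC)(CC)OS(=O)(=O)C(F)(F)F
Why: Silylation with the silyl triflate should mask the tertiary hydroxyl group, which would otherwise relactonise here and form hemiketals with the later ketones.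

Step 4
Reactants: 8 N-methoxy-N,4-dimethyl-4-[(triethylsilyl)oxy]pentanamide
Product: 9 5-methyl-5-[(triethylsilyl)oxy]hex-1-en-3-one
Conditions: vinylmagnesium bromide CH2=CHMgBr, THF, 0 °C; cold aq. NH4Cl
Reagents that add atoms: vinylmagnesium bromide, C=C[Mg]Br
Why: Weinreb ketone synthesis: the chelated tetrahedral intermediate should stop the Grignard addition at the ketone stage and release the vinyl ketone on cold work-up.

Step 5
Reactants: 5 2,6-dimethylhept-6-enal; 9 5-methyl-5-[(triethylsilyl)oxy]hex-1-en-3-one
Product: 10 (2RS,6E)-2,6,11-trimethyl-8-oxo-11-[(triethylsilyl)oxy]dodec-6-enal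
Conditions: second-generation Hoveyda–Grubbs catalyst [RuCl2(=CH-C6H4-2-O-i-Pr)(H2IMes)] (H2IMes = 1,3-dimesitylimidazolidin-2-ylidene, 5 mol %), CH2Cl2, 40 °C
Reagents that add atoms: none
Why: Olefin cross-metathesis of a 1,1-disubstituted olefin with an electron-poor vinyl ketone should favour the cross product with loss of ethene and give mainly the (E)-trisubstituted enone, the aldehyde and the silyl ether being tolerated; any (Z)-isomer can be carried on because the olefin is consumed in step 6.

Step 6
Reactants: 10 (2RS,6E)-2,6,11-trimethyl-8-oxo-11-[(triethylsilyl)oxy]dodec-6-enal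
Product: 13 (3aR,7aS)-3a,7a-dimethyl-6-{2-methyl-2-[(triethylsilyl)oxy]propyl}-1,2,3,3a,4,7a-hexahydro-5H-inden-5-one, via keto aldehyde 11 (not isolated), via aldol 12 (not isolated)
Conditions: 9-amino-9-deoxy-epi-quinine (20 mol %), CF3CO2H (40 mol %), PhMe, 40 °C, then 70 °C
Reagents that add atoms: none
Why: Proposed new method: the primary amine condenses with the α-branched aldehyde of 10 to a secondary enamine (which erases the racemic centre), whose β-carbon adds 5-exo-trig to the β-carbon of the ammonium-hydrogen-bonded enone to give keto aldehyde 11 and so closes ring B with both quaternary carbons, after which the ketone condenses through its α′-CH2 with the neopentyl aldehyde in a 6-(enolendo)-exo-trig aldol closure of ring A (12) and loses water to 13. The closest known reaction types are the amine-catalysed enantioselective Michael–aldol (Robinson-type) annulation of α,α-disubstituted aldehydes with enones and the amine-catalysed intramolecular Michael addition of aldehydes to enones, neither of which has been shown to join two fully substituted carbons. C7a of 13 (the former aldehyde α-carbon) is set by the catalyst, which shields one face of the enamine, and C3a (the former enone β-carbon) follows from the ring constraint, because a compact ene-like transition state with the enamine N–H bridged to the enone oxygen places the formyl and acylmethyl groups cis and only the cis adduct can reach the aldol closure, so the absolute configuration does not depend on the E/Z purity of 10. The step needs enamine formation at the aldehyde and not at the hindered ketone (aldehydes condense far faster), conjugate and not 1,2-addition (five- against seven-membered ring) and aldol closure through the α′-CH2 and not the α-CH2 of the ketone (six- against four-membered ring), all of which the chain lengths of 10 secure. Heating is expected to be needed because the acceptor is β,β-disubstituted, and any trans adduct should stay behind as separable keto aldehyde.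

Step 7
Reactants: 14 4-methoxy-2-methylphenol; 15 1-bromo-3-methylbut-2-ene (prenyl bromide)
Product: 16 4-methoxy-2-methyl-6-(3-methylbut-2-en-1-yl)phenol
Conditions: NaH, PhMe, 0 °C to rt
Reagents that add atoms: none
Why: In a non-polar solvent the tight sodium phenoxide ion pair should be alkylated at carbon (ortho C-alkylation of a phenoxide), and since only one ortho position is free and the para position is blocked the prenyl group should enter at C6.

Step 8
Reactants: 16 4-methoxy-2-methyl-6-(3-methylbut-2-en-1-yl)phenol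
Product: 17 tert-butyl[4-methoxy-2-methyl-6-(3-methylbut-2-en-1-yl)phenoxy]dimethylsilane
Conditions: t-BuMe2SiCl, imidazole, DMF, 40 °C
Reagents that add atoms: tert-butyldimethylsilyl chloride, CC(C)(C)[Si](C)(C)Cl
Why: Standard silylation should protect the phenol against the allylic chloride, the organobarium reagent and the chromium oxidant of the later steps.

Step 9
Reactants: 17 tert-butyl[4-methoxy-2-methyl-6-(3-methylbut-2-en-1-yl)phenoxy]dimethylsilane
Product: 18 (E)-4-{2-[(tert-butyldimethylsilyl)oxy]-5-methoxy-3-methylphenyl}-2-methylbut-2-en-1-ol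
Conditions: SeO2 (cat.), t-BuOOH, salicylic acid (cat.), CH2Cl2, 0 °C to rt
Reagents that add atoms: tert-butyl hydroperoxide, CC(C)(C)OO
Why: Riley allylic oxidation (ene reaction, then [2,3]-sigmatropic shift) should hydroxylate the (E)-methyl group at the more substituted olefin carbon selectively and thereby fix the E geometry of the side chain.

Step 10
Reactants: 18 (E)-4-{2-[(tert-butyldimethylsilyl)oxy]-5-methoxy-3-methylphenyl}-2-methylbut-2-en-1-ol
Product: 19 tert-butyl{2-[(E)-4-chloro-3-methylbut-2-en-1-yl]-4-methoxy-6-methylphenoxy}dimethylsilane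
Conditions: PPh3, N-chlorosuccinimide, THF, 0 °C to rt
Reagents that add atoms: N-chlorosuccinimide, O=C1CCC(=O)N1Cl
Why: Appel-type chlorination should turn the primary allylic alcohol into the chloride by SN2 displacement of the oxyphosphonium ion, without allylic transposition or loss of the E geometry.

Step 11
Reactants: 19 tert-butyl{2-[(E)-4-chloro-3-methylbut-2-en-1-yl]-4-methoxy-6-methylphenoxy}dimethylsilane; 13 (3aR,7aS)-3a,7a-dimethyl-6-{2-methyl-2-[(triethylsilyl)oxy]propyl}-1,2,3,3a,4,7a-hexahydro-5H-inden-5-one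
Product: 21 (3aR,7aS)-5-[(E)-4-{2-[(tert-butyldimethylsilyl)oxy]-5-methoxy-3-methylphenyl}-2-methylbut-2-en-1-yl]-3a,7a-dimethyl-6-{2-methyl-2-[(triethylsilyl)oxy]propyl}-2,3,3a,4,5,7a-hexahydro-1H-inden-5-ol (mixture of C5 epimers), via allylbarium chloride 20 (not isolated)
Conditions: Li, biphenyl, THF, rt (lithium biphenylide LiC12H10), then BaI2 (finely divided zerovalent barium); 19, −78 °C; 13, −78 °C; aq. NH4Cl
Reagents that add atoms: none
Why: Allylbarium reagents made at −78 °C from activated zerovalent barium are known to add 1,2 to ketones at their unsubstituted (α) terminus with retention of the olefin geometry, so 20 should attack the ring-A ketone through its CH2 group; the new carbinol centre is of no consequence because it is removed in step 12.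

Step 12
Reactants: 21 (3aR,7aS)-5-[(E)-4-{2-[(tert-butyldimethylsilyl)oxy]-5-methoxy-3-methylphenyl}-2-methylbut-2-en-1-yl]-3a,7a-dimethyl-6-{2-methyl-2-[(triethylsilyl)oxy]propyl}-2,3,3a,4,5,7a-hexahydro-1H-inden-5-ol
Product: 22 (3aR,7aR)-6-[(E)-4-{2-[(tert-butyldimethylsilyl)oxy]-5-methoxy-3-methylphenyl}-2-methylbut-2-en-1-yl]-3a,7a-dimethyl-5-{2-methyl-2-[(triethylsilyl)oxy]propyl}-1,2,3,3a,7,7a-hexahydro-4H-inden-4-one
Conditions: pyridinium chlorochromate [C5H5NH][CrO3Cl], SiO2, CH2Cl2, rt
Reagents that add atoms: pyridinium chlorochromate, [O-][Cr](=O)(=O)Cl.c1cc[nH+]cc1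
Why: Dauben–Babler oxidative transposition: the tertiary allylic chromate ester should shift [3,3] to the secondary allylic position next to the quaternary carbon and be oxidised there, which places the carbonyl at C4 and the tetrasubstituted double bond at C5=C6 without touching the quaternary centres.

Step 13
Reactants: 22 (3aR,7aR)-6-[(E)-4-{2-[(tert-butyldimethylsilyl)oxy]-5-methoxy-3-methylphenyl}-2-methylbut-2-en-1-yl]-3a,7a-dimethyl-5-{2-methyl-2-[(triethylsilyl)oxy]propyl}-1,2,3,3a,7,7a-hexahydro-4H-inden-4-one
Product: 23 (3aR,7aR)-5-(2-hydroxy-2-methylpropyl)-6-[(E)-4-(2-hydroxy-5-methoxy-3-methylphenyl)-2-methylbut-2-en-1-yl]-3a,7a-dimethyl-1,2,3,3a,7,7a-hexahydro-4H-inden-4-one (CNP0158008.2)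
Conditions: Bu4NF, AcOH, THF, 0 °C to rt
Reagents that add atoms: none
Why: Buffered fluoride should cleave the aryl silyl ether and the tertiary triethylsilyl ether in one operation, the acetic acid keeping the phenoxide from isomerising the skipped diene into conjugation with the enone.

**Compound list**

1 | 4-bromo-2-methylbut-1-ene | C=C(C)CCBr | starting material
2 | methacrolein (2-methylprop-2-enal) | C=C(C)C=O | starting material
3 | (3-methylbut-3-en-1-yl)magnesium bromide | C=C(C)CC[Mg]Br | intermediate
4 | [(2,6-dimethylhepta-1,6-dien-1-yl)oxy]trimethylsilane (E/Z mixture) | C=C(C)CCCC(C)=CO[Si](C)(C)C | intermediate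
5 | 2,6-dimethylhept-6-enal (racemic) | C=C(C)CCCC(C)C=O | intermediate
6 | 5,5-dimethyldihydrofuran-2(3H)-one | CC1(C)CCC(=O)O1 | starting material
7 | 4-hydroxy-N-methoxy-N,4-dimethylpentanamide | CON(C)C(=O)CCC(C)(C)O | intermediate
8 | N-methoxy-N,4-dimethyl-4-[(triethylsilyl)oxy]pentanamide | CON(C)C(=O)CCC(C)(C)O[Si](CC)(CC)CC | intermediate
9 | 5-methyl-5-[(triethylsilyl)oxy]hex-1-en-3-one | C=CC(=O)CCC(C)(C)O[Si](CC)(CC)CC | intermediate
10 | (2RS,6E)-2,6,11-trimethyl-8-oxo-11-[(triethylsilyl)oxy]dodec-6-enal | O=CC(C)CCC/C(C)=C/C(=O)CCC(C)(C)O[Si](CC)(CC)CC | intermediate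
11 | (1R,2R)-1,2-dimethyl-2-{5-methyl-2-oxo-5-[(triethylsilyl)oxy]hexyl}cyclopentane-1-carbaldehyde | O=C[C@]1(C)CCC[C@]1(C)CC(=O)CCC(C)(C)O[Si](CC)(CC)CC | intermediate
12 | (3aR,7aR)-7-hydroxy-3a,7a-dimethyl-6-{2-methyl-2-[(triethylsilyl)oxy]propyl}octahydro-5H-inden-5-one (mixture of C6 and C7 epimers) | O=C1C(CC(C)(C)O[Si](CC)(CC)CC)C(O)[C@]2(C)CCC[C@]2(C)C1 | intermediate
13 | (3aR,7aS)-3a,7a-dimethyl-6-{2-methyl-2-[(triethylsilyl)oxy]propyl}-1,2,3,3a,4,7a-hexahydro-5H-inden-5-one | O=C1C(CC(C)(C)O[Si](CC)(CC)CC)=C[C@]2(C)CCC[C@]2(C)C1 | intermediate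
14 | 4-methoxy-2-methylphenol | COc1ccc(O)c(C)c1 | starting material
15 | 1-bromo-3-methylbut-2-ene (prenyl bromide) | CC(C)=CCBr | starting material
16 | 4-methoxy-2-methyl-6-(3-methylbut-2-en-1-yl)phenol | COc1cc(C)c(O)c(CC=C(C)C)c1 | intermediate
17 | tert-butyl[4-methoxy-2-methyl-6-(3-methylbut-2-en-1-yl)phenoxy]dimethylsilane | COc1cc(C)c(O[Si](C)(C)C(C)(C)C)c(CC=C(C)C)c1 | intermediate
18 | (E)-4-{2-[(tert-butyldimethylsilyl)oxy]-5-methoxy-3-methylphenyl}-2-methylbut-2-en-1-ol | COc1cc(C)c(O[Si](C)(C)C(C)(C)C)c(C/C=C(\C)CO)c1 | intermediate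
19 | tert-butyl{2-[(E)-4-chloro-3-methylbut-2-en-1-yl]-4-methoxy-6-methylphenoxy}dimethylsilane | COc1cc(C)c(O[Si](C)(C)C(C)(C)C)c(C/C=C(\C)CCl)c1 | intermediate
20 | [(E)-4-{2-[(tert-butyldimethylsilyl)oxy]-5-methoxy-3-methylphenyl}-2-methylbut-2-en-1-yl]barium chloride | COc1cc(C)c(O[Si](C)(C)C(C)(C)C)c(C/C=C(\C)C[Ba]Cl)c1 | intermediate
21 | (3aR,7aS)-5-[(E)-4-{2-[(tert-butyldimethylsilyl)oxy]-5-methoxy-3-methylphenyl}-2-methylbut-2-en-1-yl]-3a,7a-dimethyl-6-{2-methyl-2-[(triethylsilyl)oxy]propyl}-2,3,3a,4,5,7a-hexahydro-1H-inden-5-ol (mixture of C5 epimers) | COc1cc(C)c(O[Si](C)(C)C(C)(C)C)c(C/C=C(\C)CC2(O)C(CC(C)(C)O[Si](CC)(CC)CC)=C[C@]3(C)CCC[C@]3(C)C2)c1 | intermediate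
22 | (3aR,7aR)-6-[(E)-4-{2-[(tert-butyldimethylsilyl)oxy]-5-methoxy-3-methylphenyl}-2-methylbut-2-en-1-yl]-3a,7a-dimethyl-5-{2-methyl-2-[(triethylsilyl)oxy]propyl}-1,2,3,3a,7,7a-hexahydro-4H-inden-4-one | COc1cc(C)c(O[Si](C)(C)C(C)(C)C)c(C/C=C(\C)CC2=C(CC(C)(C)O[Si](CC)(CC)CC)C(=O)[C@]3(C)CCC[C@]3(C)C2)c1 | intermediate
23 | (3aR,7aR)-5-(2-hydroxy-2-methylpropyl)-6-[(E)-4-(2-hydroxy-5-methoxy-3-methylphenyl)-2-methylbut-2-en-1-yl]-3a,7a-dimethyl-1,2,3,3a,7,7a-hexahydro-4H-inden-4-one | COc1cc(C)c(O)c(C/C=C(\C)CC2=C(CC(C)(C)O)C(=O)[C@]3(C)CCC[C@]3(C)C2)c1 | target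

**Step count and risks**

Total step count: 13. Longest linear sequence: 8 steps (steps 2, 3, 4, 5, 6, 11, 12, 13).

Most at risk is step 6, the proposed new method. The hindered enamine may fail to add to the β,β-disubstituted enone, or may add with poor facial control because the geometry of the fully substituted enamine is not fixed. The fallback uses known chemistry, sets out from 10 and comes back at 13. The Michael–aldol condensation is run without chiral control under classical enamine conditions (pyrrolidine, AcOH, PhMe, reflux with removal of water) and should give 13 together with its mirror image, the (3aS,7aR)-enone F1. The mixture is treated with lithiated (S)-N,S-dimethyl-S-phenylsulfoximine (n-BuLi, THF, −78 °C). The adducts of 13, the β-hydroxysulfoximine F2, are separated from those of F1 by chromatography and thermolysed (PhMe, reflux) to return 13.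

Second is step 11. The allylbarium reagent may bond through its substituted terminus (allylic transposition), lose its E geometry if it warms, or merely enolise the ketone. The fallback sets out from 13 and 14 and comes back at 21.
- Ring side: Barbier propargylation of 13 (propargyl bromide, Zn, THF) should give the homopropargylic alcohol F3. Zirconium-catalysed carboalumination (Me3Al, (C5H5)2ZrCl2, CH2Cl2) gives the (E)-alkenylalane F4, which is coupled in the same flask with the benzylic chloride F8 (Pd(PPh3)4, THF) to give 21.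
- Aryl side: F8 comes from 14 by ortho-formylation (MgCl2, Et3N, paraformaldehyde, MeCN, reflux) to the salicylaldehyde F5, silylation (t-BuMe2SiCl, imidazole, DMF) to the silyl ether F6, reduction (NaBH4, MeOH) to the benzylic alcohol F7 and chlorination (PPh3, N-chlorosuccinimide, THF).

Third is step 12. The acidic chromium reagent may dehydrate the tertiary allylic alcohol to a triene, or oxidise the doubly activated ArCH2–CH= methylene. The fallback sets out from 21 and comes back at 22. Rhenium-catalysed 1,3-transposition of the hydroxyl group (Ph3SiOReO3 (cat.), Et2O, 0 °C) should give the secondary allylic alcohol F9, which is oxidised with Dess–Martin periodinane (NaHCO3, CH2Cl2) to 22.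

**Further compounds**

F1 | step 6 | (3aS,7aR)-3a,7a-dimethyl-6-{2-methyl-2-[(triethylsilyl)oxy]propyl}-1,2,3,3a,4,7a-hexahydro-5H-inden-5-one (mirror image of 13) | O=C1C(CC(C)(C)O[Si](CC)(CC)CC)=C[C@@]2(C)CCC[C@@]2(C)C1
F2 | step 6 | (3aR,7aS)-3a,7a-dimethyl-5-{[(S)-N-methyl-S-phenylsulfonimidoyl]methyl}-6-{2-methyl-2-[(triethylsilyl)oxy]propyl}-2,3,3a,4,5,7a-hexahydro-1H-inden-5-ol (C5 epimers) | CN=[S@@](CC1(O)C(CC(C)(C)O[Si](CC)(CC)CC)=C[C@]2(C)CCC[C@]2(C)C1)(=O)c1ccccc1
F3 | step 11 | (3aR,7aS)-3a,7a-dimethyl-6-{2-methyl-2-[(triethylsilyl)oxy]propyl}-5-(prop-2-yn-1-yl)-2,3,3a,4,5,7a-hexahydro-1H-inden-5-ol (C5 epimers) | C#CCC1(O)C(CC(C)(C)O[Si](CC)(CC)CC)=C[C@]2(C)CCC[C@]2(C)C1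
F4 | step 11 | (E)-alkenyl(dimethyl)alane from F3, as its dimethylaluminium alkoxide | C[Al](C)/C=C(\C)CC1(O[Al](C)C)C(CC(C)(C)O[Si](CC)(CC)CC)=C[C@]2(C)CCC[C@]2(C)C1
F5 | step 11 | 2-hydroxy-5-methoxy-3-methylbenzaldehyde | COc1cc(C)c(O)c(C=O)c1
F6 | step 11 | 2-[(tert-butyldimethylsilyl)oxy]-5-methoxy-3-methylbenzaldehyde | COc1cc(C)c(O[Si](C)(C)C(C)(C)C)c(C=O)c1
F7 | step 11 | {2-[(tert-butyldimethylsilyl)oxy]-5-methoxy-3-methylphenyl}methanol | COc1cc(C)c(O[Si](C)(C)C(C)(C)C)c(CO)c1
F8 | step 11 | tert-butyl[2-(chloromethyl)-4-methoxy-6-methylphenoxy]dimethylsilane | COc1cc(C)c(O[Si](C)(C)C(C)(C)C)c(CCl)c1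
F9 | step 12 | (3aR,7aR)-6-[(E)-4-{2-[(tert-butyldimethylsilyl)oxy]-5-methoxy-3-methylphenyl}-2-methylbut-2-en-1-yl]-3a,7a-dimethyl-5-{2-methyl-2-[(triethylsilyl)oxy]propyl}-2,3,3a,4,7,7a-hexahydro-1H-inden-4-ol (C4 epimers) | COc1cc(C)c(O[Si](C)(C)C(C)(C)C)c(C/C=C(\C)CC2=C(CC(C)(C)O[Si](CC)(CC)CC)C(O)[C@]3(C)CCC[C@]3(C)C2)c1
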